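**Retrosynthetic overview**

1. Kazinol D ⇐ its tris-MOM ether 12 (acetal cleavage) ⇐ one Pd/norbornene (Catellani-type) three-component coupling of iodochroman 5, alkyl iodide 11 and prenyl-Bpin. This makes the C6–CH2 bond between the two halves and the neighbouring C5–prenyl bond in the same operation.
2. Enabling feature: in the 2,2-dimethylchroman bicycle the prenyl carbon C5 lies between the ring-fusion carbon C4a and the linker carbon C6. A C5 iodide therefore has exactly one blocked ortho position (C4a) and one ortho C–H (C6), which is what ortho-alkylation/ipso-termination needs. C5 is also para to the C8 oxygen, so the iodide can be placed by plain phenol iodination.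
3. 5 ⇐ 2,2-dimethylchroman-8-ol ⇐ Kabbe condensation of 2',3'-dihydroxyacetophenone with acetone, then removal of the C4 carbonyl.
4. 11 ⇐ 4,6-dibromoresorcinol: one bromine becomes the 3-hydroxypropyl chain (aryllithium/oxetane), the other the 1,1-dimethylallyl group (γ-selective Suzuki coupling with prenyl-Bpin).
5. Ring order: both benzene rings are bought; the pyran ring of the chroman is the only ring built (step 1); no ring is formed afterwards.

Key step: step 9

Remark on the chemistry: kazinol D has no stereocentre and no stereogenic double bond, so no step needs stereocontrol. Chroman numbering (O1, C2 … C8a) is used for ring B throughout.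

**Route**

Step 1
Reactants: 1 1-(2,3-dihydroxyphenyl)ethanone
Product: 2 8-hydroxy-2,2-dimethylchroman-4-one
Conditions: acetone (5 equiv), pyrrolidine (0.5 equiv), EtOH, 60 °C, N2
Reagents that add atoms: acetone, CC(C)=O
Why: Kabbe condensation: the acetyl group condenses with acetone under enamine/iminium catalysis to the β,β-dimethyl enone, and the 2'-phenol closes the pyran ring by oxa-Michael addition with loss of water only, while the 3'-OH cannot cyclise and stays free.

Step 2
Reactants: 2 8-hydroxy-2,2-dimethylchroman-4-one
Product: 3 2,2-dimethylchroman-8-ol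
Conditions: Et3SiH (3 equiv), TFA, 60 °C
Reagents that add atoms: none
Why: Ionic hydrogenation of an aryl ketone: hydride transfer to the protonated carbonyl, ionisation of the benzylic alcohol to a cation stabilised by the ortho ring oxygen O1, and a second hydride transfer give the C4 methylene.

Step 3
Reactants: 3 2,2-dimethylchroman-8-ol
Product: 4 5-iodo-2,2-dimethylchroman-8-ol
Conditions: NIS (1.05 equiv), TsOH (cat.), MeCN, 0 °C to rt
Reagents that add atoms: N-iodosuccinimide, O=C1CCC(=O)N1I
Why: Electrophilic aromatic iodination: the free phenol is the strongest donor and should direct the bulky iodonium reagent to its para position C5 in preference to ortho C7, while C6 is activated only by the ether oxygen.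

Step 4
Reactants: 4 5-iodo-2,2-dimethylchroman-8-ol
Product: 5 5-iodo-8-(methoxymethoxy)-2,2-dimethylchroman
Conditions: NaH, MOMCl, DMF, 0 °C
Reagents that add atoms: chloromethyl methyl ether, COCCl
Why: Williamson-type O-alkylation of the sodium phenoxide gives the MOM acetal, which keeps the phenoxide from being O-alkylated by iodide 11 in step 9.

Step 5
Reactants: 6 4,6-dibromobenzene-1,3-diol
Product: 7 1,5-dibromo-2,4-bis(methoxymethoxy)benzene
Conditions: NaH (2.2 equiv), MOMCl (2.2 equiv), DMF, 0 °C
Reagents that add atoms: chloromethyl methyl ether, COCCl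
Why: Double Williamson-type O-alkylation of the bis-phenoxide protects both phenols as base-stable acetals that survive organolithium and palladium chemistry.

Step 6
Reactants: 7 1,5-dibromo-2,4-bis(methoxymethoxy)benzene
Product: 9 3-[5-bromo-2,4-bis(methoxymethoxy)phenyl]propan-1-ol, via aryllithium 8 (not isolated)
Conditions: n-BuLi (1.0 equiv), THF, −78 °C; oxetane (2 equiv), BF3·OEt2 (1.2 equiv), −78 °C; aq. NH4Cl
Reagents that add atoms: oxetane, C1COC1
Why: Bromine–lithium exchange of one of the two equivalent bromides (the electron-rich aryllithium should resist a second exchange) followed by BF3-activated SN2 opening of oxetane installs the three-carbon chain with a terminal alcohol.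

Step 7
Reactants: 9 3-[5-bromo-2,4-bis(methoxymethoxy)phenyl]propan-1-ol
Product: 10 3-[2,4-bis(methoxymethoxy)-5-(2-methylbut-3-en-2-yl)phenyl]propan-1-ol
Conditions: prenyl-Bpin (1.5 equiv), Pd2(dba)3/bulky dialkylbiarylphosphine (γ-selective ligand set), aq. K3PO4, THF, 40 °C
Reagents that add atoms: 4,4,5,5-tetramethyl-2-(3-methylbut-2-enyl)-1,3,2-dioxaborolane (prenyl-Bpin), CC(C)=CCB1OC(C)(C)C(C)(C)O1
Why: γ-Selective Suzuki–Miyaura coupling of a 3,3-disubstituted allylboronate: SE2′ transmetallation places palladium on the tertiary carbon and fast reductive elimination forms the aryl–quaternary carbon bond of the 1,1-dimethylallyl group; the free alcohol is tolerated.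

Step 8
Reactants: 10 3-[2,4-bis(methoxymethoxy)-5-(2-methylbut-3-en-2-yl)phenyl]propan-1-ol
Product: 11 1-(3-iodopropyl)-2,4-bis(methoxymethoxy)-5-(2-methylbut-3-en-2-yl)benzene
Conditions: PPh3, I2, imidazole, CH2Cl2, 0 °C to rt
Reagents that add atoms: iodine, II
Why: Appel iodination: the alkoxyphosphonium ion is displaced by iodide in an SN2 step under near-neutral conditions that leave the MOM acetals and the hindered vinyl group untouched.

Step 9
Reactants: 5 5-iodo-8-(methoxymethoxy)-2,2-dimethylchroman; 11 1-(3-iodopropyl)-2,4-bis(methoxymethoxy)-5-(2-methylbut-3-en-2-yl)benzene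
Product: 12 6-{3-[2,4-bis(methoxymethoxy)-5-(2-methylbut-3-en-2-yl)phenyl]propyl}-8-(methoxymethoxy)-2,2-dimethyl-5-(3-methylbut-2-enyl)chroman
Conditions: 5 (1.0 equiv), 11 (1.3 equiv), Pd(OAc)2 (10 mol %), P(2-furyl)3 (22 mol %), norbornene (1 equiv), Cs2CO3 (3 equiv), H2O (5 equiv), prenyl-Bpin (1.5 equiv, slow addition), MeCN, 80 °C
Reagents that add atoms: 4,4,5,5-tetramethyl-2-(3-methylbut-2-enyl)-1,3,2-dioxaborolane (prenyl-Bpin), CC(C)=CCB1OC(C)(C)C(C)(C)O1
Why: Proposed new method: Pd(0) inserts into the C5–I bond of 5, norbornene carbopalladation and palladation of C6–H give the five-membered aryl–norbornyl palladacycle, which adds the primary iodide 11 (Pd(IV)) and reductively eliminates to form the C6–CH2 bond; C5 is then flanked by C4a and the new chain, so norbornene is expelled by β-carbon elimination and the 2,6-disubstituted aryl–Pd(II) is prenylated by transmetallation with prenyl-Bpin and reductive elimination. The closest known reaction type is the Catellani ortho-alkylation of ortho-substituted aryl iodides with primary alkyl iodides terminated by Suzuki coupling with arylboronic acids, together with the α-selective Pd-catalysed coupling of prenylboronates with aryl halides; the new element is an allylboronate as terminator. No ring of the product is closed: the only ring formed is the transient palladacycle (closed by C–H metalation, opened again by β-carbon elimination), and no stereocentre is created. The step needs a single alkylation at C6, secured because C6 is the only ortho C–H and the C4a substituent supplies the ortho effect; it needs chemoselectivity, secured because the aryl iodide adds to Pd(0) while the alkyl iodide reacts only with the electron-rich palladacycle and the boronate is added slowly; and it needs linear prenyl transfer, secured because after SE2′ transmetallation the σ-allyl equilibrates through the η3 form and reductive elimination at the tertiary terminus next to a 2,6-disubstituted aryl group is sterically prohibitive. The neopentyl-type vinyl group of 11 is too hindered to act as a Heck acceptor.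

Step 10
Reactants: 12 6-{3-[2,4-bis(methoxymethoxy)-5-(2-methylbut-3-en-2-yl)phenyl]propyl}-8-(methoxymethoxy)-2,2-dimethyl-5-(3-methylbut-2-enyl)chroman
Product: 13 kazinol D
Conditions: 3 M HCl, MeOH, 45 °C
Reagents that add atoms: none
Why: Acid-catalysed acetal exchange with methanol removes the three MOM groups; the ring-B prenyl group has no ortho phenol (its neighbours are C4a and C6) and the monosubstituted alkene of the 1,1-dimethylallyl group protonates only slowly, so both should survive mild acid.

**Compound list**

1 | 1-(2,3-dihydroxyphenyl)ethanone | CC(=O)c1cccc(O)c1O | starting material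
2 | 8-hydroxy-2,2-dimethylchroman-4-one | CC1(C)CC(=O)c2cccc(O)c2O1 | intermediate
3 | 2,2-dimethylchroman-8-ol | CC1(C)CCc2cccc(O)c2O1 | intermediate
4 | 5-iodo-2,2-dimethylchroman-8-ol | CC1(C)CCc2c(I)ccc(O)c2O1 | intermediate
5 | 5-iodo-8-(methoxymethoxy)-2,2-dimethylchroman | COCOc1ccc(I)c2c1OC(C)(C)CC2 | intermediate
6 | 4,6-dibromobenzene-1,3-diol | Oc1cc(O)c(Br)cc1Br | starting material
7 | 1,5-dibromo-2,4-bis(methoxymethoxy)benzene | COCOc1cc(OCOC)c(Br)cc1Br | intermediate
8 | [5-bromo-2,4-bis(methoxymethoxy)phenyl]lithium | [Li]c1cc(Br)c(OCOC)cc1OCOC | intermediate (not isolated)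
9 | 3-[5-bromo-2,4-bis(methoxymethoxy)phenyl]propan-1-ol | OCCCc1cc(Br)c(OCOC)cc1OCOC | intermediate
10 | 3-[2,4-bis(methoxymethoxy)-5-(2-methylbut-3-en-2-yl)phenyl]propan-1-ol | C=CC(C)(C)c1cc(CCCO)c(OCOC)cc1OCOC | intermediate
11 | 1-(3-iodopropyl)-2,4-bis(methoxymethoxy)-5-(2-methylbut-3-en-2-yl)benzene | C=CC(C)(C)c1cc(CCCI)c(OCOC)cc1OCOC | intermediate
12 | 6-{3-[2,4-bis(methoxymethoxy)-5-(2-methylbut-3-en-2-yl)phenyl]propyl}-8-(methoxymethoxy)-2,2-dimethyl-5-(3-methylbut-2-enyl)chroman | C=CC(C)(C)c1cc(CCCc2cc(OCOC)c3c(c2CC=C(C)C)CCC(C)(C)O3)c(OCOC)cc1OCOC | intermediate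
13 | kazinol D, 4-{3-[8-hydroxy-2,2-dimethyl-5-(3-methylbut-2-enyl)chroman-6-yl]propyl}-6-(2-methylbut-3-en-2-yl)benzene-1,3-diol | C=CC(C)(C)c1cc(CCCc2cc(O)c3c(c2CC=C(C)C)CCC(C)(C)O3)c(O)cc1O | target

**Step count**

Total steps: 10 (steps 1–4 ring-B branch, steps 5–8 ring-A branch, steps 9–10 after union).
Longest linear sequence: 6 steps (1–4, 9, 10 or 5–8, 9, 10).

**Steps most likely to fail**

Step 9 (proposed new method). The boronate may couple at the ipso carbon before the ortho alkylation has taken place. Prenyl transfer may occur through the tertiary terminus and give the branched isomer. Iodide 11 may be consumed by hydrolysis or elimination before the palladacycle captures it. The fallback uses only known reactions, sets out from 5 and comes back at 12. Bromination of 5 with NBS in MeCN should go para to the ring oxygen O1 and give 6-bromo-5-iodo-8-(methoxymethoxy)-2,2-dimethylchroman F1. An α-selective Suzuki–Miyaura coupling with prenyl-Bpin (Pd-PEPPSI-IPent, KOH, THF), which should engage the more reactive C–I bond first, would give 6-bromo-8-(methoxymethoxy)-2,2-dimethyl-5-(3-methylbut-2-enyl)chroman F2. Zinc insertion into 11 (Zn dust, LiCl, THF) would give {3-[2,4-bis(methoxymethoxy)-5-(2-methylbut-3-en-2-yl)phenyl]propyl}zinc iodide F3. A Negishi sp2–sp3 coupling of F2 with F3 (Pd(OAc)2, CPhos, THF, rt to 50 °C) would then form the same C6–CH2 bond and deliver 12.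

Step 7. γ-Selectivity may erode towards the linear prenyl arene, and reductive elimination to a quaternary carbon next to the OMOM group may be slow enough for protodeboronation to win. The fallback sets out from 7 and comes back at 10, installing the 1,1-dimethylallyl group by copper chemistry before the chain. 3-Methylbut-2-enyl pyridine-2-carboxylate F4 is prepared from prenol and picolinic acid (DCC, DMAP). Aryllithium 8, generated from 7 as in step 6, is converted with MgBr2·OEt2 and CuBr·SMe2 into [5-bromo-2,4-bis(methoxymethoxy)phenyl]copper F5. Its anti-SN2′ allylic substitution on F4 should give 1-bromo-2,4-bis(methoxymethoxy)-5-(2-methylbut-3-en-2-yl)benzene F6. Bromine–lithium exchange of F6 (n-BuLi, THF, −78 °C) gives [2,4-bis(methoxymethoxy)-5-(2-methylbut-3-en-2-yl)phenyl]lithium F7, which opens oxetane under BF3·OEt2 activation to give 10.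

Step 6. BF3 may cleave the MOM acetals or tie up the aryllithium as an unreactive ate complex, and the aryllithium may be butylated by the 1-bromobutane formed in the exchange. The fallback sets out from 7 (through 8) and comes back at 9, building the chain in two stages without a Lewis acid. Aryllithium 8 is trapped with allyl bromide (−78 °C to 0 °C) to give 1-allyl-5-bromo-2,4-bis(methoxymethoxy)benzene F8. Anti-Markovnikov hydroboration with 9-BBN (THF, rt) gives 9-{3-[5-bromo-2,4-bis(methoxymethoxy)phenyl]propyl}-9-borabicyclo[3.3.1]nonane F9, which is oxidised in the same flask (NaOH, H2O2) to 9.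

**Further compounds**

F1 | step 9 | 6-bromo-5-iodo-8-(methoxymethoxy)-2,2-dimethylchroman | COCOc1cc(Br)c(I)c2c1OC(C)(C)CC2
F2 | step 9 | 6-bromo-8-(methoxymethoxy)-2,2-dimethyl-5-(3-methylbut-2-enyl)chroman | COCOc1cc(Br)c(CC=C(C)C)c2c1OC(C)(C)CC2
F3 | step 9 | {3-[2,4-bis(methoxymethoxy)-5-(2-methylbut-3-en-2-yl)phenyl]propyl}zinc iodide | C=CC(C)(C)c1cc(CCC[Zn]I)c(OCOC)cc1OCOC
F4 | step 7 | 3-methylbut-2-enyl pyridine-2-carboxylate | CC(C)=CCOC(=O)c1ccccn1
F5 | step 7 | [5-bromo-2,4-bis(methoxymethoxy)phenyl]copper | [Cu]c1cc(Br)c(OCOC)cc1OCOC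
F6 | step 7 | 1-bromo-2,4-bis(methoxymethoxy)-5-(2-methylbut-3-en-2-yl)benzene | C=CC(C)(C)c1cc(Br)c(OCOC)cc1OCOC
F7 | step 7 | [2,4-bis(methoxymethoxy)-5-(2-methylbut-3-en-2-yl)phenyl]lithium | [Li]c1cc(C(C)(C)C=C)c(OCOC)cc1OCOC
F8 | step 6 | 1-allyl-5-bromo-2,4-bis(methoxymethoxy)benzene | C=CCc1cc(Br)c(OCOC)cc1OCOC
F9 | step 6 | 9-{3-[5-bromo-2,4-bis(methoxymethoxy)phenyl]propyl}-9-borabicyclo[3.3.1]nonane | COCOc1cc(OCOC)c(CCCB2C3CCCC2CCC3)cc1Br
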